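The cycloheptenone is opened at two bonds, C5–C6 and the ring-fusion bond C3a–C8a (azulene numbering: C1 carbinol, C3a quaternary carbon, C4 ketone, C8 ester carbon). The C4 carbonyl with its neighbours C3a and C5 is an oxyallyl cation in disguise, and C6–C7–C8–C8a is a butadiene that carries the C8 oxygen as an enol ether, while C1–C2–C3 of the cyclopentane serves as tether. An intramolecular (4+3) cycloaddition of a 2-ethoxyallyl cation with a 2-silyloxydiene thus closes both rings at once under control of the C1 carbinol. The acyclic precursor is assembled from (S)-terpinen-4-ol by ozonolysis and two carbonyl additions. Directed reduction, acylation and dehydrogenation complete the target.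

Key step: step 7

Assumption: commercial (S)-(+)-terpinen-4-ol of high enantiomeric purity is used; the C6 methyl centre created in step 7 is carried as an epimer mixture because it becomes sp2 in step 10.

Step 1
Reactants: 1 (S)-terpinen-4-ol; 2 triethylsilyl trifluoromethanesulfonate
Product: 3 triethyl{[(1S)-4-methyl-1-(propan-2-yl)cyclohex-3-en-1-yl]oxy}silane
Conditions: TESOTf, 2,6-lutidine, CH2Cl2, 0 °C to rt
Reagents that add atoms: triethylsilyl trifluoromethanesulfonate, CC[Si](CC)(CC)OS(=O)(=O)C(F)(F)F
Why: Silylation of the hindered tertiary alcohol with a silyl triflate and a pyridine base (silyl ether protection) masks the hydroxyl that would otherwise trap the cation of step 7; the stereocentre is not touched.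

Step 2
Reactants: 3 triethyl{[(1S)-4-methyl-1-(propan-2-yl)cyclohex-3-en-1-yl]oxy}silane
Product: 5 (3S)-6-oxo-3-(propan-2-yl)-3-[(triethylsilyl)oxy]heptanal, via secondary ozonide 4 (not isolated)
Conditions: O3, CH2Cl2, −78 °C; then PPh3, −78 °C to rt
Reagents that add atoms: ozone, [O-][O+]=O
Why: Ozonolysis with reductive work-up cleaves the only C=C bond and should deliver the methyl ketone (future C3a) and the aldehyde (future C8) in one operation, the carbinol carbon being untouched.

Step 3
Reactants: 5 (3S)-6-oxo-3-(propan-2-yl)-3-[(triethylsilyl)oxy]heptanal; 6 (E)-1-bromoprop-1-ene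
Product: 8 (5S,8E)-7-hydroxy-5-(propan-2-yl)-5-[(triethylsilyl)oxy]dec-8-en-2-one (C7 epimers), via (E)-prop-1-enylchromium dichloride 7 (not isolated)
Conditions: CrCl2 (4 equiv), NiCl2 (2 mol %), DMF, rt
Reagents that add atoms: (E)-1-bromoprop-1-ene, C/C=C/Br
Why: The Nozaki–Hiyama–Kishi alkenylation should add the organochromium reagent to the aldehyde and not to the methyl ketone and keeps the E geometry of the bromide; the new carbinol centre forms as a mixture that is removed by oxidation in step 5.

Step 4
Reactants: 8 (5S,8E)-7-hydroxy-5-(propan-2-yl)-5-[(triethylsilyl)oxy]dec-8-en-2-one; 9 ethyl vinyl ether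
Product: 11 (6S,9E)-2-ethoxy-3-methyl-6-(propan-2-yl)-6-[(triethylsilyl)oxy]undeca-1,9-diene-3,8-diol (C3 and C8 epimers), via 1-ethoxyvinyllithium 10 (not isolated)
Conditions: 9, t-BuLi, THF, −78 to 0 °C; then 8, −78 °C; aq. NaHCO3
Reagents that add atoms: ethyl vinyl ether (as 1-ethoxyvinyllithium), C=COCC
Why: 1,2-Addition of an alpha-alkoxyvinyllithium (acyl anion equivalent) to the methyl ketone, with the secondary alcohol protected in the flask as its lithium alkoxide, installs C4 and C5; the configuration of the new tertiary carbinol is irrelevant because this carbon is ionised in step 7.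

Step 5
Reactants: 11 (6S,9E)-2-ethoxy-3-methyl-6-(propan-2-yl)-6-[(triethylsilyl)oxy]undeca-1,9-diene-3,8-diol
Product: 12 (2E,6S)-10-ethoxy-9-hydroxy-9-methyl-6-(propan-2-yl)-6-[(triethylsilyl)oxy]undeca-2,10-dien-4-one (C9 epimers)
Conditions: MnO2 (activated, excess), K2CO3, CH2Cl2, rt
Reagents that add atoms: none
Why: Activated MnO2 should oxidise only the allylic secondary alcohol to the enone (allylic alcohol oxidation) under neutral heterogeneous conditions that leave the acid-labile enol ether, the tertiary alcohol and the silyl ether intact.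

Step 6
Reactants: 12 (2E,6S)-10-ethoxy-9-hydroxy-9-methyl-6-(propan-2-yl)-6-[(triethylsilyl)oxy]undeca-2,10-dien-4-one; 13 tert-butyldimethylsilyl chloride
Product: 15 (2E,4Z,6R)-4-[(tert-butyldimethylsilyl)oxy]-10-ethoxy-9-methyl-6-(propan-2-yl)-6-[(triethylsilyl)oxy]undeca-2,4,10-trien-9-ol (C9 epimers), via dilithium alkoxide dienolate 14 (not isolated)
Conditions: LiN(i-Pr)2 (2.3 equiv), THF/DMPU, −78 °C; TBSCl (1.2 equiv), −78 to −30 °C; aq. NaHCO3
Reagents that add atoms: tert-butyldimethylsilyl chloride, CC(C)(C)[Si](C)(C)Cl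
Why: Kinetic deprotonation of the enone at the alpha-prime methylene (future C8a) and O-silylation of the cross-conjugated dienolate (silyl enol ether formation) should give the 2-silyloxydiene, expected as the Z enol ether because the bulky C1 substituent avoids the propenyl group; the hindered tertiary lithium alkoxide is not silylated by TBSCl and returns as the free alcohol on work-up.

Step 7
Reactants: 15 (2E,4Z,6R)-4-[(tert-butyldimethylsilyl)oxy]-10-ethoxy-9-methyl-6-(propan-2-yl)-6-[(triethylsilyl)oxy]undeca-2,4,10-trien-9-ol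
Product: 18 (1R,3aS,8aR)-1-hydroxy-3a,6-dimethyl-1-(propan-2-yl)octahydroazulene-4,8-dione (trans-fused, C6 epimers), via 2-ethoxyallyl cation 16 (not isolated), via bis(enol ether) cycloadduct 17 (not isolated)
Conditions: Tf2O (1.2 equiv), 2,6-lutidine (3 equiv), CH2Cl2, −78 °C; then aq. HF, MeCN, 0 °C
Reagents that add atoms: water, O
Why: O-Triflation of the only free hydroxyl and loss of triflate give the 2-ethoxyallyl cation 16, whose termini C3a and C5 are captured by the termini C8a and C6 of the tethered 2-silyloxydiene, in concert or in two fast steps that start at C3a–C8a; loss of the C5 proton to lutidine leaves the bis(enol ether) 17, which aqueous HF hydrolyses together with the triethylsilyl ether. The closest known reaction type is the intramolecular (4+3) cycloaddition of 2-alkoxyallylic cations, generated from tertiary 2-alkoxyallylic alcohols with Tf2O and 2,6-lutidine, with tethered 1,3-dienes. The cyclopentane closes by bonding of diene terminus C8a to cation terminus C3a through the three-carbon tether (5-exo at the diene, the ring-fusion bond), and the cycloheptene closes by the second bond C5–C6 of the same (4+3) event. C8a is controlled by the C1 stereocentre, because the diene should react in the rotamer that holds isopropyl anti to the enol ether double bond and the smaller silyloxy group gauche, which places C8 cis to the C1 oxygen; C3a follows from an extended transition state that keeps the bulky alkoxyallyl unit trans to C8 and so gives the trans ring fusion, whereas C6 forms without need of control. The step needs ionisation at C3a and not at the allylic C1 silyl ether, which is secured because Tf2O activates only the free hydroxyl under lutidine buffering without any Lewis acid, and it needs seven-ring closure at C6 in place of five-ring closure at C8, which the s-cis diene with its more accessible terminus should favour.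

Step 8
Reactants: 18 (1R,3aS,8aR)-1-hydroxy-3a,6-dimethyl-1-(propan-2-yl)octahydroazulene-4,8-dione
Product: 19 (1R,3aS,8S,8aS)-1,8-dihydroxy-3a,6-dimethyl-1-(propan-2-yl)octahydroazulen-4(1H)-one (C6 epimers)
Conditions: Me4NBH(OAc)3, MeCN/AcOH (1:1), −30 to 0 °C
Reagents that add atoms: none
Why: Evans–Saksena hydroxyl-directed reduction: the C1 hydroxyl exchanges onto boron and delivers hydride intramolecularly to the face of the C8 ketone on which it sits, so the new C8 hydroxyl should end up anti to the C1 hydroxyl (8S), while the C4 ketone, which has no hydroxyl within reach on its face, is not reduced by the triacetoxyborohydride.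

Step 9
Reactants: 19 (1R,3aS,8S,8aS)-1,8-dihydroxy-3a,6-dimethyl-1-(propan-2-yl)octahydroazulen-4(1H)-one; 20 4-acetoxybenzoic acid
Product: 22 (1R,3aS,8S,8aS)-1-hydroxy-3a,6-dimethyl-4-oxo-1-(propan-2-yl)decahydroazulen-8-yl 4-acetoxybenzoate (C6 epimers), via mixed anhydride 21 (not isolated)
Conditions: 20, 2,4,6-trichlorobenzoyl chloride, Et3N, THF, rt; then 19, DMAP, toluene, rt
Reagents that add atoms: 4-acetoxybenzoic acid, CC(=O)Oc1ccc(cc1)C(O)=O
Why: Yamaguchi esterification through the mixed anhydride should acylate the secondary C8 hydroxyl with retention, the tertiary C1 hydroxyl being too hindered to react.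

Step 10
Reactants: 22 (1R,3aS,8S,8aS)-1-hydroxy-3a,6-dimethyl-4-oxo-1-(propan-2-yl)decahydroazulen-8-yl 4-acetoxybenzoate
Product: 23 (1R,3aS,8S,8aS)-1-hydroxy-3a,6-dimethyl-4-oxo-1-(propan-2-yl)-1,2,3,3a,4,7,8,8a-octahydroazulen-8-yl 4-acetoxybenzoate
Conditions: IBX (2.5 equiv), DMSO/fluorobenzene, 70 °C
Reagents that add atoms: none
Why: IBX dehydrogenation of a ketone to its enone: C4 can enolise only towards C5 because C3a is quaternary, so the C5=C6 double bond is the only possible outcome and the uncontrolled C6 centre disappears.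

Step 11
Reactants: 23 (1R,3aS,8S,8aS)-1-hydroxy-3a,6-dimethyl-4-oxo-1-(propan-2-yl)-1,2,3,3a,4,7,8,8a-octahydroazulen-8-yl 4-acetoxybenzoate
Product: 24 (1R,3aS,8S,8aS)-1-hydroxy-3a,6-dimethyl-4-oxo-1-(propan-2-yl)-1,2,3,3a,4,7,8,8a-octahydroazulen-8-yl 4-hydroxybenzoate (target)
Conditions: NH4OAc, MeOH/H2O (4:1), rt
Reagents that add atoms: none
Why: Near-neutral methanolysis (selective ester cleavage) should remove the aryl acetate, an activated phenyl ester, much faster than the hindered secondary benzoate and avoids base-induced elimination across the enone.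

Compound list

1 | (S)-terpinen-4-ol, (1S)-4-methyl-1-(propan-2-yl)cyclohex-3-en-1-ol | CC1=CC[C@](O)(C(C)C)CC1 | starting material
2 | triethylsilyl trifluoromethanesulfonate | CC[Si](CC)(CC)OS(=O)(=O)C(F)(F)F | starting material
3 | triethyl{[(1S)-4-methyl-1-(propan-2-yl)cyclohex-3-en-1-yl]oxy}silane | CC1=CC[C@](O[Si](CC)(CC)CC)(C(C)C)CC1 | intermediate
4 | secondary ozonide of 3, 1-methyl-4-(propan-2-yl)-4-[(triethylsilyl)oxy]-7,8,9-trioxabicyclo[4.2.1]nonane (carbinol carbon as in 3, bridgehead epimers) | CC12CC[C@@](O[Si](CC)(CC)CC)(C(C)C)CC(OO1)O2 | intermediate (not isolated)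
5 | (3S)-6-oxo-3-(propan-2-yl)-3-[(triethylsilyl)oxy]heptanal | O=CC[C@](O[Si](CC)(CC)CC)(C(C)C)CCC(C)=O | intermediate
6 | (E)-1-bromoprop-1-ene | C/C=C/Br | starting material
7 | (E)-prop-1-enylchromium dichloride | C/C=C/[Cr](Cl)Cl | intermediate (not isolated)
8 | (5S,8E)-7-hydroxy-5-(propan-2-yl)-5-[(triethylsilyl)oxy]dec-8-en-2-one (C7 epimers) | C/C=C/C(O)C[C@](O[Si](CC)(CC)CC)(C(C)C)CCC(C)=O | intermediate
9 | ethyl vinyl ether | C=COCC | starting material
10 | 1-ethoxyvinyllithium | [Li]C(=C)OCC | intermediate (not isolated)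
11 | (6S,9E)-2-ethoxy-3-methyl-6-(propan-2-yl)-6-[(triethylsilyl)oxy]undeca-1,9-diene-3,8-diol (C3 and C8 epimers) | C/C=C/C(O)C[C@](O[Si](CC)(CC)CC)(C(C)C)CCC(C)(O)C(=C)OCC | intermediate
12 | (2E,6S)-10-ethoxy-9-hydroxy-9-methyl-6-(propan-2-yl)-6-[(triethylsilyl)oxy]undeca-2,10-dien-4-one (C9 epimers) | C/C=C/C(=O)C[C@](O[Si](CC)(CC)CC)(C(C)C)CCC(C)(O)C(=C)OCC | intermediate
13 | tert-butyldimethylsilyl chloride | CC(C)(C)[Si](C)(C)Cl | starting material
14 | dilithium alkoxide (Z)-dienolate of 12 | C/C=C/C(O[Li])=C/[C@](O[Si](CC)(CC)CC)(C(C)C)CCC(C)(O[Li])C(=C)OCC | intermediate (not isolated)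
15 | (2E,4Z,6R)-4-[(tert-butyldimethylsilyl)oxy]-10-ethoxy-9-methyl-6-(propan-2-yl)-6-[(triethylsilyl)oxy]undeca-2,4,10-trien-9-ol (C9 epimers) | C/C=C/C(O[Si](C)(C)C(C)(C)C)=C/[C@](O[Si](CC)(CC)CC)(C(C)C)CCC(C)(O)C(=C)OCC | intermediate
16 | 2-ethoxyallyl cation from 15 (tertiary terminus at the former carbinol carbon), triflate salt | C/C=C/C(O[Si](C)(C)C(C)(C)C)=C/[C@](O[Si](CC)(CC)CC)(C(C)C)CC[C+](C)C(=C)OCC.[O-]S(=O)(=O)C(F)(F)F | intermediate (not isolated)
17 | (1R,3aS,8aS)-8-[(tert-butyldimethylsilyl)oxy]-4-ethoxy-3a,6-dimethyl-1-(propan-2-yl)-1-[(triethylsilyl)oxy]-1,2,3,3a,6,8a-hexahydroazulene (trans-fused, C6 epimers) | CC1C=C(OCC)[C@@]2(C)CC[C@@](O[Si](CC)(CC)CC)(C(C)C)[C@@H]2C(O[Si](C)(C)C(C)(C)C)=C1 | intermediate (not isolated)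
18 | (1R,3aS,8aR)-1-hydroxy-3a,6-dimethyl-1-(propan-2-yl)octahydroazulene-4,8-dione (trans-fused, C6 epimers) | CC1CC(=O)[C@@]2(C)CC[C@@](O)(C(C)C)[C@@H]2C(=O)C1 | intermediate
19 | (1R,3aS,8S,8aS)-1,8-dihydroxy-3a,6-dimethyl-1-(propan-2-yl)octahydroazulen-4(1H)-one (C6 epimers) | CC1CC(=O)[C@@]2(C)CC[C@@](O)(C(C)C)[C@@H]2[C@@H](O)C1 | intermediate
20 | 4-acetoxybenzoic acid | CC(=O)Oc1ccc(cc1)C(O)=O | starting material
21 | 4-acetoxybenzoic 2,4,6-trichlorobenzoic anhydride | CC(=O)Oc1ccc(cc1)C(=O)OC(=O)c1c(Cl)cc(Cl)cc1Cl | intermediate (not isolated)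
22 | (1R,3aS,8S,8aS)-1-hydroxy-3a,6-dimethyl-4-oxo-1-(propan-2-yl)decahydroazulen-8-yl 4-acetoxybenzoate (C6 epimers) | CC1CC(=O)[C@@]2(C)CC[C@@](O)(C(C)C)[C@@H]2[C@@H](OC(=O)c2ccc(OC(C)=O)cc2)C1 | intermediate
23 | (1R,3aS,8S,8aS)-1-hydroxy-3a,6-dimethyl-4-oxo-1-(propan-2-yl)-1,2,3,3a,4,7,8,8a-octahydroazulen-8-yl 4-acetoxybenzoate | CC1=CC(=O)[C@@]2(C)CC[C@@](O)(C(C)C)[C@@H]2[C@@H](OC(=O)c2ccc(OC(C)=O)cc2)C1 | intermediate
24 | (1R,3aS,8S,8aS)-1-hydroxy-3a,6-dimethyl-4-oxo-1-(propan-2-yl)-1,2,3,3a,4,7,8,8a-octahydroazulen-8-yl 4-hydroxybenzoate | CC1=CC(=O)[C@@]2(C)CC[C@@](O)(C(C)C)[C@@H]2[C@@H](OC(=O)c2ccc(O)cc2)C1 | target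

Total step count: 11. Longest linear sequence: 11 steps (1 to 24).

Steps most likely to fail

1. Step 7. After ionisation the cation may lose a proton, may be captured at one carbon only so that the seven-membered ring does not close, or may close with low preference for the trans ring fusion. The fallback replaces the cycloaddition by a stepwise alkylation and Michael ring closure. Setting out from 15, the same ionisation (Tf2O, 2,6-lutidine, CH2Cl2, −78 °C) is quenched with aqueous NaHCO3, so that the product of the first carbon–carbon bond is isolated as the ethoxyvinyl cyclopentyl enone F1. TMSOTf in CH2Cl2 at −78 °C should then promote an intramolecular Mukaiyama–Michael addition of the enol ether carbon C5 to the enone carbon C6 and give, after aqueous work-up, the triethylsilyl-protected diketone F2. Aqueous HF in MeCN removes the silyl group, and the route is rejoined at 18.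

2. Step 8. Exchange of the hindered tertiary hydroxyl onto boron may be slow, so that hydride is not delivered intramolecularly and the C8 alcohol forms with the wrong configuration or not at all. The fallback sets C8 by inversion. Setting out from 18, chelation-controlled reduction with Zn(BH4)2 in Et2O at −20 °C (external hydride attack on the zinc chelate of the hydroxy ketone) should give the C8-epimeric syn diol F3. Mitsunobu esterification of F3 with 20 (PPh3, DIAD, toluene, 0 °C to rt) inverts C8 and returns to the route at 22.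

3. Step 10. Enolisation of the ketone next to the quaternary carbon may be too slow for the oxidant, or oxidation may run on to the dienone with loss of the benzoate. The fallback is the two-stage Saegusa–Ito sequence. Setting out from 22, TMSOTf and Et3N in CH2Cl2 at 0 °C should give the bis(trimethylsilyl) enol ether F4 (silyl enol ether at C4–C5, silyl ether at C1). Pd(OAc)2 in MeCN at rt then gives the trimethylsilyl-protected enone F5. Brief treatment with citric acid in MeOH frees the tertiary alcohol, and the route is rejoined at 23.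

Further compounds

F1 | step 7 | (E)-1-[2-(1-ethoxyethenyl)-2-methyl-5-(propan-2-yl)-5-(triethylsilyloxy)cyclopentyl]but-2-en-1-one, ring configuration as in 18 | C=C(OCC)[C@@]1(C)CC[C@@](O[Si](CC)(CC)CC)(C(C)C)[C@@H]1C(=O)/C=C/C
F2 | step 7 | 1-O-triethylsilyl ether of 18 | CC1CC(=O)[C@@]2(C)CC[C@@](O[Si](CC)(CC)CC)(C(C)C)[C@@H]2C(=O)C1
F3 | step 8 | C8 epimer of 19 (C1 and C8 hydroxyls syn) | CC1CC(=O)[C@@]2(C)CC[C@@](O)(C(C)C)[C@@H]2[C@H](O)C1
F4 | step 10 | bis(trimethylsilyl) derivative of 22 (C4–C5 enol ether and C1 silyl ether) | CC1C=C(O[Si](C)(C)C)[C@@]2(C)CC[C@@](O[Si](C)(C)C)(C(C)C)[C@@H]2[C@@H](OC(=O)c2ccc(OC(C)=O)cc2)C1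
F5 | step 10 | 1-O-trimethylsilyl ether of 23 | CC1=CC(=O)[C@@]2(C)CC[C@@](O[Si](C)(C)C)(C(C)C)[C@@H]2[C@@H](OC(=O)c2ccc(OC(C)=O)cc2)C1
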